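**Plan**

- Retrosynthesis: after O–tert-butyl cleavage and quinone/hydroquinone adjustment, the ring is opened at the C1(=O)–C6(CH3) bond and contracted to a 4-alkenyl-4-hydroxycyclobutenone. Then the carbinol–alkenyl bond is cut (alkenyllithium + tert-butyl methyl squarate), then the side-chain C1'–C2' bond (alkenylalane + 2-bromoallylic bromide), then the chain in C3 and C1+C1 increments back to geranylgeraniol.
- Enabling feature: ring carbons C1(=O), C2(OH), C3(OMe) and C4(=O) are four contiguous oxygenated carbons, which is the squarate four-membered ring. C5(hexaprenyl)=C6(CH3) is a 1,1,2-trisubstituted alkene whose CH terminus can close onto a ketene carbon.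
- Forward order: chain extension (steps 1–5), C4 dibromide (6–8), chain/C4 coupling (9), mixed squarate (10–11), union (12), the only ring (13), oxidation and deprotection (14–15).
- Stereochemistry: the target has no stereocentre. Three E olefins come from geranylgeraniol and two from syn carboaluminations (steps 3 and 9). The geometry of the alkenyl donor comes from a syn hydrostannation (step 6).

Key step: step 13

Remark: all-E geranylgeraniol 1 is taken as the purchased C20 source; cyclobutenone 20 is formed racemic at its carbinol carbon, which becomes an aromatic carbon in step 13.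

Name shorthand: "hexaprenyl" = (2E,6E,10E,14E,18E)-3,7,11,15,19,23-hexamethyltetracosa-2,6,10,14,18,22-hexaen-1-yl.

**Route**

Step 1
Reactants: 1 all-E geranylgeraniol
Product: 2 all-E geranylgeranyl bromide
Conditions: PBr3 (0.4 equiv), Et2O, 0 °C
Reagents that add atoms: phosphorus tribromide BrP(Br)Br
Why: SN2 bromination of a primary allylic alcohol through its bromophosphite at low temperature is standard for polyprenols and should leave the 2E olefin in place.

Step 2
Reactants: 2 all-E geranylgeranyl bromide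
Product: 4 (5E,9E,13E)-6,10,14,18-tetramethylnonadeca-5,9,13,17-tetraen-1-yne, via trimethylsilyl enyne 3 (not isolated)
Conditions: 1-(trimethylsilyl)propyne, n-BuLi, THF, –78 to –20 °C; add 2, –78 °C to rt; then EtOH, NaOEt (cat.), 50 °C
Reagents that add atoms: 1-(trimethylsilyl)propyne CC#C[Si](C)(C)C
Why: The propargylic lithium reagent alkylates the primary allylic bromide by SN2 without allylic transposition, and ethoxide-catalysed protodesilylation in the same flask frees the terminal alkyne (a known three-carbon homologation of prenyl halides).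

Step 3
Reactants: 4 (5E,9E,13E)-6,10,14,18-tetramethylnonadeca-5,9,13,17-tetraen-1-yne
Product: 6 all-E geranylfarnesol, via alkenylalane 5 (not isolated)
Conditions: Me3Al (2 equiv), Cp2ZrCl2 (0.25 equiv), CH2Cl2, 0 °C to rt; evaporate; n-BuLi, THF, –78 °C; (CH2O)n, to rt
Reagents that add atoms: trimethylaluminium C[Al](C)C; paraformaldehyde (as formaldehyde) C=O
Why: Negishi zirconium-catalysed carboalumination adds methyl and aluminium syn across the terminal alkyne with methyl on the internal carbon, and the derived alanate is hydroxymethylated with retention, so the new trisubstituted olefin is E.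

Step 4
Reactants: 6 all-E geranylfarnesol
Product: 7 all-E geranylfarnesyl bromide
Conditions: PBr3 (0.4 equiv), Et2O, 0 °C
Reagents that add atoms: phosphorus tribromide BrP(Br)Br
Why: Same SN2 allylic bromination as in step 1.

Step 5
Reactants: 7 all-E geranylfarnesyl bromide
Product: 9 (5E,9E,13E,17E)-6,10,14,18,22-pentamethyltricosa-5,9,13,17,21-pentaen-1-yne, via trimethylsilyl enyne 8 (not isolated)
Conditions: 1-(trimethylsilyl)propyne, n-BuLi, THF, –78 to –20 °C; add 7, –78 °C to rt; then EtOH, NaOEt (cat.), 50 °C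
Reagents that add atoms: 1-(trimethylsilyl)propyne CC#C[Si](C)(C)C
Why: Same propargylation and protodesilylation as in step 2, giving the C28 alkyne that carries isoprene units two to six of the side chain.

Step 6
Reactants: 10 but-2-yn-1-ol
Product: 11 (E)-2-(tributylstannyl)but-2-en-1-ol
Conditions: Bu3SnH (1.1 equiv, slow addition), PdCl2(PPh3)2 (2 mol %), THF, rt
Reagents that add atoms: tributyltin hydride CCCC[SnH](CCCC)CCCC
Why: Palladium-catalysed hydrostannation adds H and Sn syn and, for primary propargylic alcohols, places tin mainly on the carbon next to the carbinol, giving tin trans to methyl; the minor distal regioisomer should be removable by chromatography.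

Step 7
Reactants: 11 (E)-2-(tributylstannyl)but-2-en-1-ol
Product: 12 (E)-2-bromobut-2-en-1-ol
Conditions: Br2 (1.0 equiv), CH2Cl2, –78 °C
Reagents that add atoms: bromine BrBr
Why: Bromodestannylation is an ipso electrophilic substitution that proceeds with retention of alkene geometry and is faster than bromine addition to the olefin at low temperature.

Step 8
Reactants: 12 (E)-2-bromobut-2-en-1-ol
Product: 13 (E)-1,2-dibromobut-2-ene
Conditions: PBr3 (0.4 equiv), Et2O, 0 °C
Reagents that add atoms: phosphorus tribromide BrP(Br)Br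
Why: SN2 bromination of the primary allylic alcohol; the vinylic bromide is inert and the olefin geometry is kept.

Step 9
Reactants: 9 (5E,9E,13E,17E)-6,10,14,18,22-pentamethyltricosa-5,9,13,17,21-pentaen-1-yne; 13 (E)-1,2-dibromobut-2-ene
Product: 15 (2E,5E,9E,13E,17E,21E)-3-bromo-6,10,14,18,22,26-hexamethylheptacosa-2,5,9,13,17,21,25-heptaene, via alkenylalane 14 (not isolated)
Conditions: Me3Al (2 equiv), Cp2ZrCl2 (0.25 equiv), CH2Cl2, 0 °C to rt; evaporate; THF, 13 (1.3 equiv), Pd(PPh3)4 (5 mol %), rt
Reagents that add atoms: trimethylaluminium C[Al](C)C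
Why: Negishi carboalumination sets the 2'E olefin by syn addition, and in the palladium-catalysed alkenyl–allyl coupling zerovalent palladium ionises the allylic C–Br bond much faster than the vinylic one, the alkenyl group being delivered to the unsubstituted CH2 terminus to give the skipped diene.

Step 10
Reactants: 16 dimethyl squarate
Product: 17 3-hydroxy-4-methoxycyclobut-3-ene-1,2-dione (methyl hydrogen squarate)
Conditions: NaOH (1.0 equiv), MeOH–H2O, 0 °C to rt; then HCl (1.0 equiv)
Reagents that add atoms: sodium hydroxide [Na+].[OH-]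
Why: Saponification of a vinylogous ester by addition–elimination; the resulting delocalised monoanion is deactivated towards a second attack, so one equivalent of hydroxide should stop at the half ester.

Step 11
Reactants: 17 3-hydroxy-4-methoxycyclobut-3-ene-1,2-dione
Product: 18 3-tert-butoxy-4-methoxycyclobut-3-ene-1,2-dione (tert-butyl methyl squarate)
Conditions: tert-butyl 2,2,2-trichloroacetimidate (2 equiv), CH2Cl2–cyclohexane, rt
Reagents that add atoms: tert-butyl 2,2,2-trichloroacetimidate CC(C)(C)OC(=N)C(Cl)(Cl)Cl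
Why: Imidate O-tert-butylation of an acid, here self-catalysed by the strongly acidic vinylogous acid; alkylation at either oxygen of the delocalised anion gives the same mixed squarate.

Step 12
Reactants: 15 C33 alkenyl bromide; 18 tert-butyl methyl squarate
Product: 20 2-tert-butoxy-4-hydroxy-3-methoxy-4-[(2E,5E,9E,13E,17E,21E)-6,10,14,18,22,26-hexamethylheptacosa-2,5,9,13,17,21,25-heptaen-3-yl]cyclobut-2-en-1-one (racemic), via alkenyllithium 19 (not isolated)
Conditions: t-BuLi (2.05 equiv), THF, –78 °C; cannulate into 18 (1.3 equiv), THF, –78 °C; sat. aq NH4Cl, –78 °C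
Reagents that add atoms: none
Why: Bromine–lithium exchange is fast and stereoretentive for alkenyl bromides, and the alkenyllithium adds 1,2 to a squarate ester carbonyl (known for dialkyl squarates), here expected at the carbonyl flanked by the methoxy-bearing carbon because the other carbonyl is screened by the neighbouring tert-butoxy group; the carbinol centre forms racemic and is lost on aromatisation.

Step 13
Reactants: 20 alkenyl hydroxycyclobutenone
Product: 23 2-tert-butoxy-3-methoxy-6-methyl-5-hexaprenylbenzene-1,4-diol, via dienylketene 21 (not isolated), via cyclohexadienone 22 (not isolated)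
Conditions: degassed p-xylene (0.02 M), 138 °C, Ar, about 1 h
Reagents that add atoms: none
Why: Heating opens the cyclobutenone by conrotatory four-electron electrocyclic cleavage of the C1–C4 bond, the hydroxyl rotating outward and the alkenyl group inward, to give the (3Z)-dienylketene 21. The ketene carbon then bonds to the methyl-bearing CH carbon of the alkenyl group in a disrotatory six-electron electrocyclisation that closes the six-membered carbocycle as cyclohexadienone 22, and enolisation gives the hydroquinone. The closest known reaction type is the thermal ring expansion of squarate-derived 4-alkenyl-4-hydroxycyclobutenones to hydroquinones (Moore rearrangement), including tert-butoxy-substituted cases. No stereocentre is created: the carbinol carbon of 20 and the sp3 carbon of 22 both become aromatic carbons. The selectivity needed is inward rotation of the alkenyl group, secured by the strong outward preference of the hydroxyl donor, and the E alkene geometry places hydrogen, not methyl, inside the closing terminus. The medium is neutral and metal-free, so the tert-butyl ether, the aryl–allyl unit and the chain olefins should survive, and the oxygen pattern is fixed by the connectivity of 20.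

Step 14
Reactants: 23 tert-butoxy hydroquinone
Product: 24 2-tert-butoxy-3-methoxy-6-methyl-5-hexaprenylcyclohexa-2,5-diene-1,4-dione
Conditions: Ag2O (3 equiv), MgSO4, Et2O, rt
Reagents that add atoms: none
Why: Ag2O oxidation of a hydroquinone to the quinone is neutral and anhydrous, so the tert-butyl ether and the polyene should be untouched.

Step 15
Reactants: 24 tert-butoxy quinone
Product: 25 3-demethylubiquinone-6
Conditions: CF3CO2H (5 equiv), CH2Cl2, 0 °C, 10 min; pH 7 buffer
Reagents that add atoms: none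
Why: In the quinone the tert-butoxy group is a vinylogous tert-butyl ester that ionises by E1 loss of isobutene under brief cold acid, far faster than protonation of the isolated trisubstituted olefins.

**Compound list**

1 | (2E,6E,10E)-3,7,11,15-tetramethylhexadeca-2,6,10,14-tetraen-1-ol (all-E geranylgeraniol) | OC/C=C(\C)CC/C=C(\C)CC/C=C(\C)CCC=C(C)C | starting material
2 | (2E,6E,10E)-1-bromo-3,7,11,15-tetramethylhexadeca-2,6,10,14-tetraene | BrC/C=C(\C)CC/C=C(\C)CC/C=C(\C)CCC=C(C)C | intermediate
3 | trimethyl[(5E,9E,13E)-6,10,14,18-tetramethylnonadeca-5,9,13,17-tetraen-1-yn-1-yl]silane | C[Si](C)(C)C#CCC/C=C(\C)CC/C=C(\C)CC/C=C(\C)CCC=C(C)C | intermediate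
4 | (5E,9E,13E)-6,10,14,18-tetramethylnonadeca-5,9,13,17-tetraen-1-yne | C#CCC/C=C(\C)CC/C=C(\C)CC/C=C(\C)CCC=C(C)C | intermediate
5 | dimethyl[(1E,5E,9E,13E)-2,6,10,14,18-pentamethylnonadeca-1,5,9,13,17-pentaen-1-yl]alane | C[Al](C)/C=C(\C)CC/C=C(\C)CC/C=C(\C)CC/C=C(\C)CCC=C(C)C | intermediate
6 | (2E,6E,10E,14E)-3,7,11,15,19-pentamethylicosa-2,6,10,14,18-pentaen-1-ol (all-E geranylfarnesol) | OC/C=C(\C)CC/C=C(\C)CC/C=C(\C)CC/C=C(\C)CCC=C(C)C | intermediate
7 | (2E,6E,10E,14E)-1-bromo-3,7,11,15,19-pentamethylicosa-2,6,10,14,18-pentaene | BrC/C=C(\C)CC/C=C(\C)CC/C=C(\C)CC/C=C(\C)CCC=C(C)C | intermediate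
8 | trimethyl[(5E,9E,13E,17E)-6,10,14,18,22-pentamethyltricosa-5,9,13,17,21-pentaen-1-yn-1-yl]silane | C[Si](C)(C)C#CCC/C=C(\C)CC/C=C(\C)CC/C=C(\C)CC/C=C(\C)CCC=C(C)C | intermediate
9 | (5E,9E,13E,17E)-6,10,14,18,22-pentamethyltricosa-5,9,13,17,21-pentaen-1-yne | C#CCC/C=C(\C)CC/C=C(\C)CC/C=C(\C)CC/C=C(\C)CCC=C(C)C | intermediate
10 | but-2-yn-1-ol | CC#CCO | starting material
11 | (E)-2-(tributylstannyl)but-2-en-1-ol (tin trans to methyl) | CCCC[Sn](CCCC)(CCCC)/C(CO)=C/C | intermediate
12 | (E)-2-bromobut-2-en-1-ol | Br/C(CO)=C/C | intermediate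
13 | (E)-1,2-dibromobut-2-ene | Br/C(CBr)=C/C | intermediate
14 | dimethyl[(1E,5E,9E,13E,17E)-2,6,10,14,18,22-hexamethyltricosa-1,5,9,13,17,21-hexaen-1-yl]alane | C[Al](C)/C=C(\C)CC/C=C(\C)CC/C=C(\C)CC/C=C(\C)CC/C=C(\C)CCC=C(C)C | intermediate
15 | (2E,5E,9E,13E,17E,21E)-3-bromo-6,10,14,18,22,26-hexamethylheptacosa-2,5,9,13,17,21,25-heptaene | Br/C(C/C=C(\C)CC/C=C(\C)CC/C=C(\C)CC/C=C(\C)CC/C=C(\C)CCC=C(C)C)=C/C | intermediate
16 | 3,4-dimethoxycyclobut-3-ene-1,2-dione (dimethyl squarate) | COC1=C(OC)C(=O)C1=O | starting material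
17 | 3-hydroxy-4-methoxycyclobut-3-ene-1,2-dione | COC1=C(O)C(=O)C1=O | intermediate
18 | 3-tert-butoxy-4-methoxycyclobut-3-ene-1,2-dione | COC1=C(OC(C)(C)C)C(=O)C1=O | intermediate
19 | [(2Z,5E,9E,13E,17E,21E)-6,10,14,18,22,26-hexamethylheptacosa-2,5,9,13,17,21,25-heptaen-3-yl]lithium (lithium trans to the C1 methyl, same geometry as 15) | [Li]/C(C/C=C(\C)CC/C=C(\C)CC/C=C(\C)CC/C=C(\C)CC/C=C(\C)CCC=C(C)C)=C/C | intermediate
20 | 2-tert-butoxy-4-hydroxy-3-methoxy-4-[(2E,5E,9E,13E,17E,21E)-6,10,14,18,22,26-hexamethylheptacosa-2,5,9,13,17,21,25-heptaen-3-yl]cyclobut-2-en-1-one (racemic) | O=C1C(OC(C)(C)C)=C(OC)C1(O)/C(C/C=C(\C)CC/C=C(\C)CC/C=C(\C)CC/C=C(\C)CC/C=C(\C)CCC=C(C)C)=C/C | intermediate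
21 | (3Z,5E)-2-tert-butoxy-4-hydroxy-3-methoxy-5-(hexaprenyl)hepta-1,3,5-trien-1-one | O=C=C(OC(C)(C)C)/C(OC)=C(O)\C(C/C=C(\C)CC/C=C(\C)CC/C=C(\C)CC/C=C(\C)CC/C=C(\C)CCC=C(C)C)=C\C | intermediate
22 | 2-tert-butoxy-4-hydroxy-3-methoxy-6-methyl-5-(hexaprenyl)cyclohexa-2,4-dien-1-one (racemic) | O=C1C(OC(C)(C)C)=C(OC)C(O)=C(C/C=C(\C)CC/C=C(\C)CC/C=C(\C)CC/C=C(\C)CC/C=C(\C)CCC=C(C)C)C1C | intermediate
23 | 2-tert-butoxy-3-methoxy-6-methyl-5-[(2E,6E,10E,14E,18E)-3,7,11,15,19,23-hexamethyltetracosa-2,6,10,14,18,22-hexaen-1-yl]benzene-1,4-diol | COc1c(OC(C)(C)C)c(O)c(C)c(C/C=C(\C)CC/C=C(\C)CC/C=C(\C)CC/C=C(\C)CC/C=C(\C)CCC=C(C)C)c1O | intermediate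
24 | 2-tert-butoxy-3-methoxy-6-methyl-5-[(2E,6E,10E,14E,18E)-3,7,11,15,19,23-hexamethyltetracosa-2,6,10,14,18,22-hexaen-1-yl]cyclohexa-2,5-diene-1,4-dione | COC1=C(OC(C)(C)C)C(=O)C(C)=C(C/C=C(\C)CC/C=C(\C)CC/C=C(\C)CC/C=C(\C)CC/C=C(\C)CCC=C(C)C)C1=O | intermediate
25 | 2-hydroxy-3-methoxy-6-methyl-5-[(2E,6E,10E,14E,18E)-3,7,11,15,19,23-hexamethyltetracosa-2,6,10,14,18,22-hexaen-1-yl]cyclohexa-2,5-diene-1,4-dione (3-demethylubiquinone-6) | COC1=C(O)C(=O)C(C)=C(C/C=C(\C)CC/C=C(\C)CC/C=C(\C)CC/C=C(\C)CC/C=C(\C)CCC=C(C)C)C1=O | target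

**Step count and risks**

Total steps: 15. Longest linear sequence: 10 (steps 1–5, 9, 12, 13, 14, 15).

Steps most likely to fail:

1. Step 12. The alkenyllithium may leak to the carbonyl next to the tert-butoxy carbon, which would swap the hydroxy and methoxy positions in the final quinone, and a second addition may occur. The fallback fixes the regiochemistry by connectivity instead of by steric bias. It sets out from dimethyl squarate 16 and bromide 15.
   - Noyori ketalisation of 16 (MeOSiMe3, cat. TMSOTf, CH2Cl2) should give the monoketal 2,3,4,4-tetramethoxycyclobut-2-en-1-one F1.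
   - Hydroxide (1 equiv) can displace only the vinylogous-ester methoxy group at C3, giving 3-hydroxy-2,4,4-trimethoxycyclobut-2-en-1-one F2.
   - tert-Butyl trichloroacetimidate converts F2 into 3-tert-butoxy-2,4,4-trimethoxycyclobut-2-en-1-one F3; both oxygens of the anion lead to the same compound.
   - Alkenyllithium 19, made from 15 as in step 12, adds to the single carbonyl of F3 to give the ketal carbinol 1-(C33 alkenyl)-3-tert-butoxy-2,4,4-trimethoxycyclobut-2-en-1-ol F4.
   - Mild ketal hydrolysis (oxalic acid on wet silica, CH2Cl2) unveils the carbonyl next to the tert-butoxy carbon, and the route is rejoined at 20.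

2. Step 9. Oxidative addition into the vinylic C–Br bond, methyl transfer from aluminium, or syn–anti isomerisation of the allylpalladium intermediate may erode chemoselectivity or the geometry of the bromoalkene. Geometry erosion would slow, but not redirect, the later ring closure. The fallback replaces the allylpalladium coupling by a copper-catalysed SN2 displacement. It sets out from alkenylalane 14.
   - Iodinolysis of 14 (I2, THF, –30 °C) gives the alkenyl iodide (1E,5E,9E,13E,17E)-1-iodo-2,6,10,14,18,22-hexamethyltricosa-1,5,9,13,17,21-hexaene F5.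
   - Iodine–lithium exchange (t-BuLi, –78 °C) gives the alkenyllithium F6, and MgBr2 converts it into the alkenylmagnesium bromide F7.
   - F7 is coupled with dibromide 13 under Li2CuCl4 catalysis (THF, –78 °C), conditions that favour attack at the primary allylic carbon and leave vinylic bromides alone. The route is rejoined at 15.

3. Step 15. Protonation of the chain olefins by CF3CO2H may start hydration, trifluoroacetate addition or cationic cyclisation of the polyprenyl chain before the tert-butyl group has left. The fallback avoids free protic acid. It sets out from quinone 24.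
   - TMSOTf with excess 2,6-lutidine (CH2Cl2, 0 °C) exchanges tert-butyl for silicon under buffered conditions, giving the trimethylsilyl vinylogous ester 2-(trimethylsilyloxy)-3-methoxy-6-methyl-5-hexaprenyl-1,4-benzoquinone F8.
   - F8 is cleaved by neutral methanol during work-up, and the route is rejoined at 25.

Further compounds
F1 | step 12 | 2,3,4,4-tetramethoxycyclobut-2-en-1-one | COC1=C(OC)C(OC)(OC)C1=O
F2 | step 12 | 3-hydroxy-2,4,4-trimethoxycyclobut-2-en-1-one | COC1=C(O)C(OC)(OC)C1=O
F3 | step 12 | 3-tert-butoxy-2,4,4-trimethoxycyclobut-2-en-1-one | COC1=C(OC(C)(C)C)C(OC)(OC)C1=O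
F4 | step 12 | 3-tert-butoxy-2,4,4-trimethoxy-1-[(2E,5E,9E,13E,17E,21E)-6,10,14,18,22,26-hexamethylheptacosa-2,5,9,13,17,21,25-heptaen-3-yl]cyclobut-2-en-1-ol | COC1=C(OC(C)(C)C)C(OC)(OC)C1(O)/C(C/C=C(\C)CC/C=C(\C)CC/C=C(\C)CC/C=C(\C)CC/C=C(\C)CCC=C(C)C)=C/C
F5 | step 9 | (1E,5E,9E,13E,17E)-1-iodo-2,6,10,14,18,22-hexamethyltricosa-1,5,9,13,17,21-hexaene | I/C=C(\C)CC/C=C(\C)CC/C=C(\C)CC/C=C(\C)CC/C=C(\C)CCC=C(C)C
F6 | step 9 | [(1E,5E,9E,13E,17E)-2,6,10,14,18,22-hexamethyltricosa-1,5,9,13,17,21-hexaen-1-yl]lithium | [Li]/C=C(\C)CC/C=C(\C)CC/C=C(\C)CC/C=C(\C)CC/C=C(\C)CCC=C(C)C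
F7 | step 9 | [(1E,5E,9E,13E,17E)-2,6,10,14,18,22-hexamethyltricosa-1,5,9,13,17,21-hexaen-1-yl]magnesium bromide | Br[Mg]/C=C(\C)CC/C=C(\C)CC/C=C(\C)CC/C=C(\C)CC/C=C(\C)CCC=C(C)C
F8 | step 15 | 3-methoxy-6-methyl-5-hexaprenyl-2-(trimethylsilyloxy)cyclohexa-2,5-diene-1,4-dione | COC1=C(O[Si](C)(C)C)C(=O)C(C)=C(C/C=C(\C)CC/C=C(\C)CC/C=C(\C)CC/C=C(\C)CC/C=C(\C)CCC=C(C)C)C1=O
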